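## Structural features

The target is made of two flavanone units, each with a benzo ring A, a dihydropyranone ring C and an aryl ring B on C2. The units are joined by a diaryl ether that runs from C4' of ring B of unit 1 to C6'' of ring A of unit 2. Ring A of unit 2 is therefore fully substituted except at C8'', and the ether oxygen sits between the 5''-hydroxyl and the 7''-methoxy group. The two stereocentres, C2 and C2'', are both S. They are not adjacent: ring B of unit 1, the ether oxygen and ring A of unit 2 separate them, so neither can direct the other. The fragile groups are the two flavanone rings, which open at O1–C2 by retro-oxa-Michael reaction under base (and under strong Lewis acid) and so lose configuration, and the three free phenols. The real difficulties are the crowded diaryl ether, the differentiation of 5-OH from 7-OMe in both units beside a free 4'''-OH, and the need to set two remote stereocentres in the same sense. The key step uses the make-up of ring C of unit 1: C4 is a lone carbonyl carbon, C4a and O1 (through C8a) belong to an ortho-disposed phenol, and C2–C3 is a two-carbon unit on ring B. At the flavone oxidation level these three pieces are carbon monoxide, an ortho-iodophenol and an aryl alkyne. The same analysis applies to ring C of unit 2, where the iodophenol has two equivalent ortho positions.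

## Logic of the disconnections

21 from 20. No skeletal bond is cut; two peri O–methyl bonds (O5, O5'') and the O4'''–isopropyl bond are cleaved last. The gain is that every earlier intermediate carries only ethers, all of which come from symmetric, cheap building blocks. The demand is a reagent that distinguishes the chelating peri-methoxy groups and the secondary alkyl ether from the two ordinary methoxy groups and leaves O1–C2 and O1''–C2'' intact.

20 from 19 from 18. The C2–H and C3–H bonds of both units (and, transiently, the C4–H bonds) are removed, which takes both stereocentres back to a flat, achiral bis-flavone. This is the largest simplification of the plan. The demand is a chiral catalyst that selects the same face of two independent C2=C3 bonds, followed by a mild return from the carbinol to the ketone level.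

18 from 16, 11 and 14. Ring C of unit 1 is cut at C4a–C4, C4–C3 and O1–C2. This gives a small iodophenol, carbon monoxide and a terminal alkyne that already holds all of unit 2. The gain is full convergence. The demand is carbonylative rather than direct coupling and six-membered rather than five-membered closure.

14 from 13. Only the C–Si bond is cut. The silyl cap keeps the second alkyne silent during the first annulation.

13 from 8, 11 and 10. The same three bonds are cut in ring C of unit 2. Because the two ortho positions of the parent phenol are equivalent, the crowded 5,6,7-trioxygenated pattern needs no positional control. The demand is that the capped alkyne stays inert.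

8 from 7, 7 from 5, 5 from 3 and 4, 3 from 1 and 2. The cuts are, in turn, the C–I bond, the phenolic C–O bond (from a formyl group by oxygen insertion), the sp–sp2 C–C bond and the diaryl ether C–O bond. The alkyne is placed before the iodide on purpose, so that no aryl bromide is present when palladium and carbon monoxide are used. The demand is aryl transfer to a doubly ortho-substituted phenol.

10 from 9. The alkyne C≡C bond is traced to an aldehyde by one-carbon homologation.

16 from 15. The C–I bond is cut. The demand is iodination ortho, not para, to the hydroxyl group.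

## Other disconnections considered

Alternative 1: The cut is at O1–C2 and O1''–C2''. In the forward direction a quinine- or quinidine-derived bifunctional thiourea, as the appropriate pseudoenantiomer for the 2S series, would make each free phenol of the open-chain bis(alkylidene β-keto ester) A2 add to its acceptor, giving the bis(3-tert-butoxycarbonylflavanone) A1; acid then removes both esters by decarboxylation. In its favour, both stereocentres are formed directly in the C–O bond-forming event at the flavanone oxidation level. No pressure equipment, no transition metal and no redox correction are needed, and on these points it is better than the chosen plan. Against it, A2 needs two different β-keto esters on two different phenol rings and two Knoevenagel condensations. Both acceptors carry para-oxygenated aryl groups, which are the least electrophilic and the most prone to reverse the oxa-Michael step, so configuration could erode at the closure and again during the hot acidic decarboxylation. The peri-methoxy groups and a benzyl ether still have to come off afterwards, so the final deprotection problem is equal to that of the chosen plan. In step economy the alternative is clearly longer.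

Alternative 2: The cut is at C2–C3 and C2''–C3''. KOt-Bu would shift both aroyl groups of the bis(aryl ester) A4 from oxygen to carbon to give the bis(1,3-diketone) A3, and acid cyclodehydration would then give the same bis-flavone 18. In its favour, the chemistry is classical and free of palladium, carbon monoxide and iodophenols, so the positional question of step 8 does not arise. The diaryl ether could be made by a simple SNAr reaction on a 4-fluorobenzoate. On these points it is better than the chosen plan. Because it reaches 18, it is equal in everything that follows, including the stereochemical problem. Against it, ring B of unit 1 must be brought in as a carboxylic acid, unit 2 needs a hindered ortho-hydroxyacetophenone, two chelated phenols must be aroylated, and the strongly basic and then strongly acidic steps put the isopropyl ether at risk. It takes about four operations for the two pyranone rings where the chosen plan takes two.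

Alternative 3: The cut is at C4a–C5 and C8–C8a, so that ring A of unit 1 is made last. The diene A7 would add across C5=C6 of the enantiopure 5-sulfinyl dihydropyranone A6, and loss of sulfenic acid and methanol would give the bis-flavanone A5. In its favour, the 5-hydroxy-7-methoxy pattern of unit 1 appears directly with a free 5-OH, and C2 can be set early by a well-established asymmetric hetero-Diels–Alder reaction; on both points it is better than the chosen plan. Against it, the method solves only unit 1. Unit 2, with its fully substituted ring A, must be made enantioselectively by other means and carried through as the aryl group of A6. The benzylic C2–O bond of A6 and that of the finished unit 2 must survive the cycloaddition and elimination conditions, the sulfinyl group costs extra steps, and 5''-O-demethylation beside a free 5-OH still remains. It is the longest and most linear of the plans and rests on the least secure precedent for a substrate of this size.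

Key step: step 9

Remarks on the chemistry:
- The (R,R) antipode of the carbene ligand is taken as the one that gives the 2S series. If a model flavone shows the opposite sense, the (S,S) antipode is used and nothing else changes.
- The carbinol centres C4 and C4'' of 19 are drawn cis to the aryl groups. Their configuration is of no consequence because step 11 removes it.
- The atom mapping of both annulations was checked: the carbon bearing iodine becomes C4a and the phenol oxygen becomes O1. No structure needed correction.
- The alkyne of ring B of unit 1 is installed with a silyl cap before the first annulation, so no aryl bromide is exposed to palladium and carbon monoxide.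

## Route

Step 1
Reactants: 1 syringaldehyde; 2 (4-bromophenyl)boronic acid
Product: 3 4-(4-bromophenoxy)-3,5-dimethoxybenzaldehyde
Conditions: Cu(OAc)2, pyridine, 4 Å MS, CH2Cl2, dry air, rt
Reagents that add atoms: none
Why: Chan–Lam O-arylation; divalent copper transfers the aryl group from boron to the phenol oxygen at room temperature and tolerates two ortho substituents, the aldehyde and the aryl bromide, while air returns copper to the divalent state.

Step 2
Reactants: 3 4-(4-bromophenoxy)-3,5-dimethoxybenzaldehyde; 4 (triisopropylsilyl)acetylene
Product: 5 3,5-dimethoxy-4-{4-[(triisopropylsilyl)ethynyl]phenoxy}benzaldehyde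
Conditions: PdCl2(PPh3)2 (cat.), CuI (cat.), Et3N, THF, 65 °C
Reagents that add atoms: none
Why: Sonogashira coupling of an unhindered aryl bromide; the bulky silyl group is chosen because it survives the peracid, carbonate, iodination and hot amine conditions of steps 3, 4 and 6.

Step 3
Reactants: 5 3,5-dimethoxy-4-{4-[(triisopropylsilyl)ethynyl]phenoxy}benzaldehyde
Product: 7 3,5-dimethoxy-4-{4-[(triisopropylsilyl)ethynyl]phenoxy}phenol, via aryl formate 6 (not isolated)
Conditions: mCPBA, CH2Cl2, 0 °C to rt; then K2CO3 (cat.), MeOH, rt
Reagents that add atoms: meta-chloroperoxybenzoic acid, O=C(OO)c1cccc(Cl)c1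
Why: Baeyer–Villiger (Dakin-type) oxidation; the trioxygenated aryl group migrates in preference to hydride, as with 3,4,5-trialkoxybenzaldehydes, and the formate is removed by methanolysis, while the silyl alkyne reacts with peracid far more slowly than the aldehyde.

Step 4
Reactants: 7 3,5-dimethoxy-4-{4-[(triisopropylsilyl)ethynyl]phenoxy}phenol
Product: 8 2-iodo-3,5-dimethoxy-4-{4-[(triisopropylsilyl)ethynyl]phenoxy}phenol
Conditions: NIS (1.0 equiv), MeCN, 0 °C, dark
Reagents that add atoms: N-iodosuccinimide, O=C1CCC(=O)N1I
Why: Electrophilic aromatic iodination; the para position is blocked and the two ortho positions are equivalent, so only one mono-iodide can form, and the alkynyl-bearing ring is much less activated than the phenol ring.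

Step 5
Reactants: 9 4-isopropoxybenzaldehyde
Product: 10 1-ethynyl-4-isopropoxybenzene
Conditions: dimethyl (1-diazo-2-oxopropyl)phosphonate, K2CO3, MeOH, rt
Reagents that add atoms: dimethyl (1-diazo-2-oxopropyl)phosphonate, COP(=O)(OC)C(=[N+]=[N-])C(C)=O
Why: Ohira–Bestmann variant of the Seyferth–Gilbert homologation; methanolysis releases the diazomethylphosphonate anion, which converts the aromatic aldehyde into the terminal alkyne by olefination, loss of nitrogen and 1,2-shift.

Step 6
Reactants: 8 2-iodo-3,5-dimethoxy-4-{4-[(triisopropylsilyl)ethynyl]phenoxy}phenol; 10 1-ethynyl-4-isopropoxybenzene; 11 carbon monoxide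
Product: 13 5,7-dimethoxy-4'-isopropoxy-6-{4-[(triisopropylsilyl)ethynyl]phenoxy}flavone, via ortho-hydroxyaryl ynone 12 (not isolated)
Conditions: PdCl2(PPh3)2 (cat.), CO (20 bar), Et2NH, 110 °C, autoclave
Reagents that add atoms: none
Why: Palladium-catalysed carbonylative annulation of a 2-iodophenol with a terminal arylacetylene; the aroyl–palladium species couples with the terminal alkyne and diethylamine steers the phenol into the six-membered closure, while the silyl-capped internal alkyne has no acidic C–H and is too hindered for carbopalladation.

Step 7
Reactants: 13 5,7-dimethoxy-4'-isopropoxy-6-{4-[(triisopropylsilyl)ethynyl]phenoxy}flavone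
Product: 14 6-(4-ethynylphenoxy)-5,7-dimethoxy-4'-isopropoxyflavone
Conditions: Bu4NF, THF, 0 °C; aqueous work-up
Reagents that add atoms: none
Why: Fluoride-induced protodesilylation of an alkynylsilane; the flavone and the aryl ethers are inert to fluoride at 0 °C.

Step 8
Reactants: 15 3,5-dimethoxyphenol
Product: 16 2-iodo-3,5-dimethoxyphenol
Conditions: NIS (1.0 equiv), CH2Cl2, −20 to 0 °C, dark
Reagents that add atoms: N-iodosuccinimide, O=C1CCC(=O)N1I
Why: Electrophilic aromatic iodination; the two equivalent positions between OH and OMe are favoured statistically and are less crowded than C4 between two methoxy groups, and hydrogen bonding of the phenol to the reagent in a non-polar solvent further favours ortho delivery.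

Step 9
Reactants: 16 2-iodo-3,5-dimethoxyphenol; 11 carbon monoxide; 14 6-(4-ethynylphenoxy)-5,7-dimethoxy-4'-isopropoxyflavone
Product: 18 5,7,5'',7''-tetra-O-methyl-4'''-O-isopropylhinokiflavone, via ortho-hydroxyaryl ynone 17 (not isolated)
Conditions: PdCl2(PPh3)2 (cat.), CO (20 bar), Et2NH–DMF, 100 °C, autoclave; 16 in excess
Reagents that add atoms: none
Why: Reduction in the flask gives zerovalent palladium, which inserts into the C–I bond of 16; uptake of CO gives an aroyl–palladium iodide, and amine-assisted exchange with the terminal alkyne of 14 followed by reductive elimination forms C4a–C4 and C4–C3 in ynone 17. Diethylamine then adds reversibly to the β-carbon of the ynone to give an enaminone, and the neighbouring phenol displaces the amine by addition–elimination, forming O1–C2 and closing ring C. The closest known reaction type is the palladium-catalysed carbonylative annulation of 2-iodophenols with terminal arylacetylenes to flavones in diethylamine. The closure is a net 6-endo-dig attack of the phenol oxygen on the alkyne (6-endo-trig on the enaminone); the 5-exo-dig path to the aurone is suppressed because the amine, not the phenoxide, makes the first bond to the β-carbon. No stereocentre is created. The step needs carbonylative rather than direct coupling, which would end in a 2-arylbenzofuran; copper-free conditions, CO pressure and the electron-rich, doubly ortho-substituted aryl–palladium species, which takes up CO quickly, should secure this. It also needs chemoselectivity within 14, where the terminal alkyne is the only palladium-reactive site and the flavone of unit 2 carries no halide and is shielded at C2'' by its aryl group against amine addition. Iodophenol 16 is used in excess because 14 is the more valuable partner.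

Step 10
Reactants: 18 5,7,5'',7''-tetra-O-methyl-4'''-O-isopropylhinokiflavone
Product: 19 (2S,4S,2''S,4''S)-bis(flavan-4-ol) corresponding to 18 (both pyranone rings reduced at C2=C3 and C4=O)
Conditions: Ru(cod)(2-methylallyl)2 / (R,R)-SINpEt·HBF4 / KOt-Bu (catalyst pre-formed), H2 (120 bar), toluene, 25–40 °C
Reagents that add atoms: none
Why: Ruthenium–N-heterocyclic carbene catalysed asymmetric hydrogenation of flavones; the C2-symmetric chiral bis(carbene) ruthenium hydride selects the face of each C2=C3 bond and so sets C2 and C2'' independently under catalyst control, then reduces each ketone, and running to the diol gives one defined oxidation level. Since both centres are set independently, most stereochemical errors should end up in the separable (2R,2''S)/(2S,2''R) diastereomers rather than in the enantiomer.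

Step 11
Reactants: 19 (2S,4S,2''S,4''S)-bis(flavan-4-ol)
Product: 20 (2S,2''S)-5,7,5'',7''-tetra-O-methyl-4'''-O-isopropyl-2,3,2'',3''-tetrahydrohinokiflavone
Conditions: Dess–Martin periodinane, CH2Cl2, 0 °C to rt
Reagents that add atoms: none
Why: Dess–Martin oxidation of the two benzylic secondary alcohols to ketones under neutral to weakly acidic conditions, which do not open the flavanone ring; C2 and C2'' are untouched, and any flavanone-level material carried from step 10 converges on 20.

Step 12
Reactants: 20 (2S,2''S)-5,7,5'',7''-tetra-O-methyl-4'''-O-isopropyl-2,3,2'',3''-tetrahydrohinokiflavone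
Product: 21 7,7''-di-O-methyltetrahydrohinokiflavone, (2S,2''S)
Conditions: BCl3, CH2Cl2, −78 to 0 °C; then H2O
Reagents that add atoms: none
Why: Lewis-acid ether cleavage; BCl3 chelates between each C4 carbonyl and its peri-methoxy oxygen and removes only those methyl groups, and it cleaves the secondary isopropyl ether much faster than an ordinary aryl methyl ether, so the 7- and 7''-methoxy groups and the diaryl ether should remain; the low temperature is meant to keep O1–C2 and O1''–C2'' closed.

## Compound list

1 | syringaldehyde (4-hydroxy-3,5-dimethoxybenzaldehyde) | COc1cc(C=O)cc(OC)c1O | starting material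
2 | (4-bromophenyl)boronic acid | OB(O)c1ccc(Br)cc1 | starting material
3 | 4-(4-bromophenoxy)-3,5-dimethoxybenzaldehyde | COc1cc(C=O)cc(OC)c1Oc1ccc(Br)cc1 | intermediate
4 | (triisopropylsilyl)acetylene | C#C[Si](C(C)C)(C(C)C)C(C)C | starting material
5 | 3,5-dimethoxy-4-{4-[(triisopropylsilyl)ethynyl]phenoxy}benzaldehyde | COc1cc(C=O)cc(OC)c1Oc1ccc(C#C[Si](C(C)C)(C(C)C)C(C)C)cc1 | intermediate
6 | 3,5-dimethoxy-4-{4-[(triisopropylsilyl)ethynyl]phenoxy}phenyl formate | COc1cc(OC=O)cc(OC)c1Oc1ccc(C#C[Si](C(C)C)(C(C)C)C(C)C)cc1 | intermediate (not isolated)
7 | 3,5-dimethoxy-4-{4-[(triisopropylsilyl)ethynyl]phenoxy}phenol | COc1cc(O)cc(OC)c1Oc1ccc(C#C[Si](C(C)C)(C(C)C)C(C)C)cc1 | intermediate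
8 | 2-iodo-3,5-dimethoxy-4-{4-[(triisopropylsilyl)ethynyl]phenoxy}phenol | COc1cc(O)c(I)c(OC)c1Oc1ccc(C#C[Si](C(C)C)(C(C)C)C(C)C)cc1 | intermediate
9 | 4-isopropoxybenzaldehyde | CC(C)Oc1ccc(C=O)cc1 | starting material
10 | 1-ethynyl-4-isopropoxybenzene | C#Cc1ccc(OC(C)C)cc1 | intermediate
11 | carbon monoxide | [C-]#[O+] | starting material
12 | 1-(6-hydroxy-2,4-dimethoxy-3-{4-[(triisopropylsilyl)ethynyl]phenoxy}phenyl)-3-(4-isopropoxyphenyl)prop-2-yn-1-one | COc1cc(O)c(C(=O)C#Cc2ccc(OC(C)C)cc2)c(OC)c1Oc1ccc(C#C[Si](C(C)C)(C(C)C)C(C)C)cc1 | intermediate (not isolated)
13 | 5,7-dimethoxy-4'-isopropoxy-6-{4-[(triisopropylsilyl)ethynyl]phenoxy}flavone | COc1cc2oc(-c3ccc(OC(C)C)cc3)cc(=O)c2c(OC)c1Oc1ccc(C#C[Si](C(C)C)(C(C)C)C(C)C)cc1 | intermediate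
14 | 6-(4-ethynylphenoxy)-5,7-dimethoxy-4'-isopropoxyflavone | C#Cc1ccc(Oc2c(OC)cc3oc(-c4ccc(OC(C)C)cc4)cc(=O)c3c2OC)cc1 | intermediate
15 | 3,5-dimethoxyphenol | COc1cc(O)cc(OC)c1 | starting material
16 | 2-iodo-3,5-dimethoxyphenol | COc1cc(O)c(I)c(OC)c1 | intermediate
17 | 6-{4-[3-(2-hydroxy-4,6-dimethoxyphenyl)-3-oxoprop-1-yn-1-yl]phenoxy}-5,7-dimethoxy-4'-isopropoxyflavone | COc1cc(O)c(C(=O)C#Cc2ccc(Oc3c(OC)cc4oc(-c5ccc(OC(C)C)cc5)cc(=O)c4c3OC)cc2)c(OC)c1 | intermediate (not isolated)
18 | 5,7,5'',7''-tetra-O-methyl-4'''-O-isopropylhinokiflavone | COc1cc(OC)c2c(c1)oc(-c1ccc(Oc3c(OC)cc4oc(-c5ccc(OC(C)C)cc5)cc(=O)c4c3OC)cc1)cc2=O | intermediate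
19 | (2S,4S,2''S,4''S)-bis(2,4-cis-flavan-4-ol) from 18, tetra-O-methyl and 4'''-O-isopropyl protected | COc1cc(OC)c2c(c1)O[C@H](c1ccc(Oc3c(OC)cc4c(c3OC)[C@@H](O)C[C@@H](c3ccc(OC(C)C)cc3)O4)cc1)C[C@@H]2O | intermediate
20 | (2S,2''S)-5,7,5'',7''-tetra-O-methyl-4'''-O-isopropyl-2,3,2'',3''-tetrahydrohinokiflavone | COc1cc(OC)c2c(c1)O[C@H](c1ccc(Oc3c(OC)cc4c(c3OC)C(=O)C[C@@H](c3ccc(OC(C)C)cc3)O4)cc1)CC2=O | intermediate
21 | (2S,2''S)-7,7''-di-O-methyltetrahydrohinokiflavone | COc1cc(O)c2c(c1)O[C@H](c1ccc(Oc3c(OC)cc4c(c3O)C(=O)C[C@@H](c3ccc(O)cc3)O4)cc1)CC2=O | target

## Step count and least certain steps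

Total step count: 12. Longest linear sequence: 10 steps (1, 2, 3, 4, 6, 7, 9, 10, 11, 12).

Step 9 (key step). The most likely failure is slow oxidative addition at the very electron-rich, doubly ortho-substituted C–I bond. That would let protodeiodination, aminocarbonylation by diethylamine or CO-free coupling (ending in benzofuran formation) overtake the wanted path, and the large, poorly soluble alkyne makes this worse. The fallback removes both the aryl iodide and the gas. Purchased 2-hydroxy-4,6-dimethoxybenzoic acid would be acetylated (Ac2O, pyridine) to 2-acetoxy-4,6-dimethoxybenzoic acid F1 and converted with oxalyl chloride and catalytic DMF into 2-acetoxy-4,6-dimethoxybenzoyl chloride F2. Acyl Sonogashira coupling of F2 with 14 (PdCl2(PPh3)2, CuI, Et3N, THF, rt) would give the ortho-acetoxyaryl ynone F3. Diethylamine in ethanol would then remove the acetate and close the ring through 17. The fallback sets out from 14 and returns to the route at 18.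

Step 10. Facial selectivity may be poor or conversion incomplete at one of the two flavones, because the substrate is large, sparingly soluble in non-polar media and carries peri-methoxy groups beside both carbonyls; the sense of induction is also an assumption. The fallback separates reduction from stereocontrol. From 18, conjugate reduction of both enones with LiBH(s-Bu)3 in THF at −78 °C would give the stereorandom bis-flavanone F4. Asymmetric transfer hydrogenation with RuCl(p-cymene)(TsDPEN) in HCO2H–Et3N, using the ligand antipode that reduces flavanone units of R configuration faster, would then leave the (2S,2''S) isomer as the only remaining diketone. It is separated from the carbinol-containing stereoisomers and returns to the route at 20. This kinetic resolution sacrifices most of the material and is a rescue only.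

Step 12. Configuration may erode at C2 or C2'' through Lewis-acid-promoted opening of the O1–C2 bonds, which the para-oxygenated B rings assist. Cleavage may also be incomplete at the hindered 5''-position, or it may extend to a 7-methoxy group. The fallback frees the phenols at the robust flavone stage and ends with a neutral step. From 18, BCl3 would give 7,7''-di-O-methylhinokiflavone F5. Benzylation (BnBr, K2CO3, DMF, 80 °C) would give the 5,5'',4'''-tri-O-benzyl bis-flavone F6. Hydrogenation as in step 10 would give the tri-O-benzyl bis(flavan-4-ol) F7, and Dess–Martin oxidation as in step 11 would give the (2S,2''S)-tri-O-benzyl bis-flavanone F8. Hydrogenolysis (H2, Pd/C, EtOAc, rt) would then remove the benzyl groups and return to the route at 21.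

Step 8. Iodination may show poor positional selectivity (C4 against C2) or run on to a di-iodide, since every free position of the ring is strongly activated. The fallback uses directed metalation. From 15, MOMCl and i-Pr2NEt would give 1,3-dimethoxy-5-(methoxymethoxy)benzene F9. Lithiation with n-BuLi in THF at 0 °C, at the position flanked by the acetal and a methoxy group, and quenching with I2 would give 2-iodo-1,5-dimethoxy-3-(methoxymethoxy)benzene F10. HCl in MeOH would remove the acetal and return to the route at 16.

Step 1. Aryl transfer to a phenol that is both doubly ortho-substituted and deactivated by the para-formyl group may be sluggish, so that protodeboronation and homocoupling of the boronic acid consume the reagent. The fallback reverses the polarity of the aryl partner. From 1, an Ullmann-type etherification with 1-bromo-4-iodobenzene (CuI, picolinic acid, K3PO4, DMSO, 90 °C), which reacts selectively at the C–I bond, would return to the route at 3.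

## Further compounds

F1 | step 9 | 2-acetoxy-4,6-dimethoxybenzoic acid | COc1cc(OC)c(C(=O)O)c(OC(C)=O)c1
F2 | step 9 | 2-acetoxy-4,6-dimethoxybenzoyl chloride | COc1cc(OC)c(C(=O)Cl)c(OC(C)=O)c1
F3 | step 9 | 6-{4-[3-(2-acetoxy-4,6-dimethoxyphenyl)-3-oxoprop-1-yn-1-yl]phenoxy}-5,7-dimethoxy-4'-isopropoxyflavone | COc1cc(OC)c(C(=O)C#Cc2ccc(Oc3c(OC)cc4oc(-c5ccc(OC(C)C)cc5)cc(=O)c4c3OC)cc2)c(OC(C)=O)c1
F4 | step 10 | stereorandom 5,7,5'',7''-tetra-O-methyl-4'''-O-isopropyl-2,3,2'',3''-tetrahydrohinokiflavone (all four stereoisomers) | COc1cc(OC)c2c(c1)OC(c1ccc(Oc3c(OC)cc4c(c3OC)C(=O)CC(c3ccc(OC(C)C)cc3)O4)cc1)CC2=O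
F5 | step 12 | 7,7''-di-O-methylhinokiflavone | COc1cc(O)c2c(c1)oc(-c1ccc(Oc3c(OC)cc4oc(-c5ccc(O)cc5)cc(=O)c4c3O)cc1)cc2=O
F6 | step 12 | 5,5'',4'''-tri-O-benzyl-7,7''-di-O-methylhinokiflavone | COc1cc(OCc2ccccc2)c2c(c1)oc(-c1ccc(Oc3c(OC)cc4oc(-c5ccc(OCc6ccccc6)cc5)cc(=O)c4c3OCc3ccccc3)cc1)cc2=O
F7 | step 12 | (2S,4S,2''S,4''S)-bis(2,4-cis-flavan-4-ol) from F6, tri-O-benzyl protected | COc1cc(OCc2ccccc2)c2c(c1)O[C@H](c1ccc(Oc3c(OC)cc4c(c3OCc3ccccc3)[C@@H](O)C[C@@H](c3ccc(OCc5ccccc5)cc3)O4)cc1)C[C@@H]2O
F8 | step 12 | (2S,2''S)-5,5'',4'''-tri-O-benzyl-7,7''-di-O-methyltetrahydrohinokiflavone | COc1cc(OCc2ccccc2)c2c(c1)O[C@H](c1ccc(Oc3c(OC)cc4c(c3OCc3ccccc3)C(=O)C[C@@H](c3ccc(OCc5ccccc5)cc3)O4)cc1)CC2=O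
F9 | step 8 | 1,3-dimethoxy-5-(methoxymethoxy)benzene | COCOc1cc(OC)cc(OC)c1
F10 | step 8 | 2-iodo-1,5-dimethoxy-3-(methoxymethoxy)benzene | COCOc1cc(OC)cc(OC)c1I
F0 | step 1 | none | none
A1 | alternative 1 | (2S,2''S)-bis(2,3-trans-3-tert-butoxycarbonylflavanone), 5,5''-di-O-methyl and 4'''-O-benzyl protected | COc1cc(OC)c2c(c1)O[C@H](c1ccc(Oc3c(OC)cc4c(c3OC)C(=O)[C@H](C(=O)OC(C)(C)C)[C@@H](c3ccc(OCc5ccccc5)cc3)O4)cc1)[C@@H](C(=O)OC(C)(C)C)C2=O
A2 | alternative 1 | open-chain bis(tert-butyl alkylidene β-keto ester) with free C8a and C8a'' phenols, mixture of alkene isomers | COc1cc(O)c(C(=O)C(C(=O)OC(C)(C)C)=Cc2ccc(Oc3c(OC)cc(O)c(C(=O)C(C(=O)OC(C)(C)C)=Cc4ccc(OCc5ccccc5)cc4)c3OC)cc2)c(OC)c1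
A3 | alternative 2 | bis(2-hydroxyaryl 1,3-diketone) | COc1cc(OC)c(C(=O)CC(=O)c2ccc(Oc3c(OC)cc(O)c(C(=O)CC(=O)c4ccc(OC(C)C)cc4)c3OC)cc2)c(O)c1
A4 | alternative 2 | bis(2-acetylaryl ester): 2-acetyl-3,5-dimethoxyphenyl 4-{3-acetyl-2,6-dimethoxy-4-[(4-isopropoxybenzoyl)oxy]phenoxy}benzoate | COc1cc(OC)c(C(C)=O)c(OC(=O)c2ccc(Oc3c(OC)cc(OC(=O)c4ccc(OC(C)C)cc4)c(C(C)=O)c3OC)cc2)c1
A5 | alternative 3 | (2S,2''S)-bis-flavanone with free 5-hydroxyl, 5''-O-methyl and 4'''-O-benzyl protected | COc1cc(O)c2c(c1)O[C@H](c1ccc(Oc3c(OC)cc4c(c3OC)C(=O)C[C@@H](c3ccc(OCc5ccccc5)cc3)O4)cc1)CC2=O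
A6 | alternative 3 | (2S)-2-aryl-5-(phenylsulfinyl)-2,3-dihydro-4H-pyran-4-one carrying the protected unit 2 flavanone on its aryl group | O=C1C[C@@H](c2ccc(Oc3c(OC)cc4c(c3OC)C(=O)C[C@@H](c3ccc(OCc5ccccc5)cc3)O4)cc2)OC=C1S(=O)c1ccccc1
A7 | alternative 3 | 1,3-dimethoxy-1-(trimethylsilyloxy)buta-1,3-diene | C=C(OC)C=C(OC)O[Si](C)(C)C
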